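The numbers in the tables were computed for substances that don't exist; scatter was added.

The easy step came first: in percent of the charge, isomer of the product A stood at 40% in the east run and 40% in the south run at 6.00 h, although the charges were 13 mM and 30 mM, so I reckoned the three runs as one curve and applied it to the three new flasks at 20 mM.

| flask | substrate | remark | time |
|---|---|---|---|
| north-west | 20 mM | run made earlier |  |
| east | 13 mM | run made earlier |  |
| south | 30 mM | run made earlier |  |
| eta | 20 mM | a closed flask charged with all of it at once and left for 5.0 h | 5.0 h |
| epsilon | 20 mM | one stirred flow tank at steady state, fed with the mixture as stated, mean residence time 15.0 h |  |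
| theta | 20 mM | one stirred flow tank at steady state, fed with the mixture as stated, mean residence time 5.0 h |  |

| run | time / h | target / % | isomer of the product A / % | third isomer / % |
|---|---|---|---|---|
| north-west | 0.250 | 34 | 4 | 0 |
| north-west | 0.500 | 33 | 4 | 2 |
| north-west | 1.33 | 33 | 14 | 4 |
| north-west | 3.00 | 25 | 29 | 2 |
| east | 0.833 | 33 | 10 | 1 |
| east | 2.00 | 28 | 21 | 3 |
| east | 4.00 | 20 | 34 | 0 |
| east | 6.00 | 17 | 40 | 2 |
| south | 0.500 | 33 | 7 | 2 |
| south | 1.00 | 32 | 11 | 1 |
| south | 2.50 | 29 | 28 | 3 |
| south | 6.00 | 20 | 40 | 5 |

(standard deviation of a reading: 1.5 percentage points)

- the set-up with the highest share of target in all that became target or isomer of the product A or third isomer or isomer of the product B, at the outlet or at the end ("none" if the first two lie within 2 percentage points) (eta / epsilon / theta / none)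
- share of target in all that became target or isomer of the product A or third isomer or isomer of the product B, at the outlet or at the end, eta
- share of target in all that became target or isomer of the product A or third isomer or isomer of the product B, at the outlet or at the end, epsilon
- share of target in all that became target or isomer of the product A or third isomer or isomer of the product B, at the outlet or at the end, theta

- the stated concentrations are those of everything mixed, before any reaction; amounts are the same in each set-up
- the earlier runs were made in a closed, stirred flask

Target reached 34% by 0.250 h in the north-west run and was still 33% at 1.33 h. I therefore treated c(substrate) + c(target) as one pool in rapid pre-equilibrium, with target a fixed fraction f of it, since that early time is far shorter than the 5.0 h of eta, which is also the mean residence time of theta. The falls of target in the east and south runs, taken together, gave 0.109 h⁻¹: this drain constant, the fraction of the pool lost per hour, is a reading with the scatter of its readings.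

I reckoned the pool left at 57.9% in eta, but in a tank the balance divides the feed by the drain constant times the residence time plus one, giving 64.7% in theta and 37.9% in epsilon. The share asked is f times the pool, divided by the charge less the substrate still in the pool.

With f as the single first reading, 34%, theta gave 38.4%. That single reading was the weak link, so I carried the earliest reading of each run back to zero time with the drain constant and averaged them to 35.3%. I committed to 32.7% for eta, 17.7% for epsilon and 39.3% for theta, which stood highest.

The forecast named theta, with 32% for eta, 18% for epsilon and 38.5% for theta, saying “The short-residence tank wins because substrate remains excluded from the share”. The flask gave theta as best, with 28.7% for eta, 22.5% for epsilon and 37.1% for theta.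

    substrate ⇌ target (K = 0.600, k = 8.70 × 10⁻⁴ s⁻¹)
    substrate ⇌ isomer of the product A (K = 3.00, k = 5.70 × 10⁻⁵ s⁻¹)
    substrate ⇌ third isomer (K = 1.60, k = 3.00 × 10⁻⁶ s⁻¹)
    target ⇌ isomer of the product B (K = 1.60, k = 1.80 × 10⁻⁵ s⁻¹)

Substrate exchanged with target first, the forward step from substrate to target alone having a half-life of 0.22 h against 3.4 h for the forward step to isomer of the product A. Isomer of the product A then grew from substrate, standing at 30.1% of the charge beside 39.3% substrate at the outlet of theta. Worked back from the simulated substrate and target, the drain was 0.132 h⁻¹ in eta and 0.0849 h⁻¹ in epsilon, either side of my 0.109 h⁻¹, and my pool for epsilon, 37.9%, fell short of the 44.0% there. For the east run at 6.00 h, whose readings went into my 0.109 h⁻¹, that constant gives a share of 27.7%, and the simulated share is 25.0%.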